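**Plan**
Numbering used in all names: ring A = C6 (spiro), C7 (=C14H2), C8, C9 (OAc), C10 (Br), C11 (CMe2). Ring B = C6, C1, C2 (Cl), C3 (CH3, Br), C4, C5.
Enabling feature: ring A is functionalised at C7 and C9, a 1,3 pair directly beside the gem-dimethyl carbon C11. Read as a cyclohexane-1,3-dione, its C8–C9–C10–C11 segment with both methyls is mesityl oxide, and C7 is a carboxyl carbon on C6 of a symmetric ring B.
Retrosynthetic cuts: C3–Br, C2–Cl and C3–CH3 (back to a C3 ketone), then C7=C14 and C10–Br (back to the 1,3-dione), then C7–C8 and the hindered C6–C11 bond.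
Forward order: ring B is bought as a ketal ester, and ring A is closed onto it in one operation (C6–C11, then C7–C8). Ring A is then dressed (C14, Br, OAc), and ring B is finished last (CH3, Cl, Br).
Stereochemistry: C6 comes from enantiotopos-selective deprotonation of the symmetric ring B ketone by a chiral lithium amide. C10 is set by equilibration under the influence of C6, and C9 by hydride delivery to the bromoketone. C2 and C3 come from a reagent-controlled Shi epoxidation, followed by inversion at C2 (chloride) and retention at C3 (bromide through a chloronium ion). Because two independent chiral reagents are used, the minor enantiomer should be shed as a diastereomer.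

Key step: step 2

Assumption: the sense of induction of the lithium amide is taken from 4-tert-butylcyclohexanone and that of the Shi catalyst from 1-substituted cyclohexenes; both reagents exist in both enantiomeric forms, so a reversed sense would change only the reagent bottle.

Step 1
Reactants: 1 ethyl 1,4-dioxaspiro[4.5]decane-8-carboxylate; 2 chlorotrimethylsilane
Product: 3 [ethoxy(1,4-dioxaspiro[4.5]decan-8-ylidene)methoxy]trimethylsilane (trimethylsilyl ketene acetal, achiral)
Conditions: LiN(i-Pr)2 (LDA), THF, −78 °C; then 2, −78 °C → rt; pentane, filtration, distillation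
Reagents that add atoms: chlorotrimethylsilane (2), C[Si](C)(C)Cl
Why: Kinetic deprotonation of the α-branched ester and O-silylation of the enolate (ketene silyl acetal formation) is reliable because C-silylation at the fully substituted C6 is sterically blocked; the two ring B arms are identical, so neither an alkene isomer nor a stereocentre arises.

Step 2
Reactants: 3 trimethylsilyl ketene acetal; 4 mesityl oxide (4-methylpent-3-en-2-one)
Product: 6 11,11-dimethylspiro[5.5]undecane-3,7,9-trione 3-ethylene ketal (achiral), via silyl enol ether 5 (not isolated)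
Conditions: MeCN, 15 kbar, 40 °C; pressure released, volatiles evaporated; KOtBu (2 equiv), THF, 0 °C → rt; cold 1 M HCl to pH 4
Reagents that add atoms: none
Why: Compression favours the strongly volume-contracting, open transition state in which the electron-rich C6 terminus of the neutral ketene acetal 3 bonds to C11, the β-carbon of 4, while silicon passes to the enone oxygen, so that the bond between the two fully substituted carbons is made without a basic enolate and is stored as silyl enol ether 5 (Mukaiyama–Michael addition). tert-Butoxide then removes the silyl group, the C9–C10 enolate so released exchanges protons through tert-butanol with the C8 methyl enolate, and the latter acylates at the ester carbon C7 with loss of ethoxide (Dieckmann-type intramolecular Claisen condensation), closing ring A in a 6-(enolexo)-exo-trig mode. The closest known reaction types are the pressure- or Lewis-acid-promoted additions of tetrasubstituted ketene silyl acetals to β,β-disubstituted enones such as 4, which join two quaternary carbons, and the Michael–Claisen annulation of 4 with malonate that gives dimedone. No stereocentre arises, since 6 retains a mirror plane containing ring A and C6 is only prochiral. The step needs 1,4- instead of 1,2-addition, which the uncharged, polarisable nucleophile and the absence of a hard counter-ion secure, and acylation through C8 instead of C10, which is secured because C10 could only close a four-membered ring. Deprotonation of the product at C8 to the delocalised diketonate is irreversible under the conditions and drains the preceding equilibria, retro-Michael cleavage included.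

Step 3
Reactants: 6 dione ketal
Product: 7 11,11-dimethylspiro[5.5]undecane-3,7,9-trione (achiral)
Conditions: 2 M HCl, THF, rt
Reagents that add atoms: water, O
Why: Acid-catalysed ketal hydrolysis frees the C3 ketone while the enolised 1,3-dione of ring A is indifferent to aqueous acid, and the product is still achiral.

Step 4
Reactants: 7 trione
Product: 8 11,11-dimethyl-9-(2-methylpropoxy)spiro[5.5]undec-8-ene-3,7-dione (achiral vinylogous ester)
Conditions: i-BuOH, TsOH·H2O (cat.), toluene, Dean–Stark, reflux; dilute aqueous acid wash
Reagents that add atoms: 2-methylpropan-1-ol, CC(C)CO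
Why: Acid-catalysed enol etherification of a cyclic 1,3-dione (vinylogous ester formation) occurs at the carbonyl the alcohol can reach, C9, because C7 is shielded by the spiro carbon, and any ketal formed at C3 falls back to the ketone in the aqueous wash; no stereocentre is formed.

Step 5
Reactants: 8 vinylogous ester ketone
Product: 10 (6S)-11,11-dimethyl-9-(2-methylpropoxy)-7-oxospiro[5.5]undeca-2,8-dien-3-yl trifluoromethanesulfonate, via lithium enolate 9 (not isolated)
Conditions: (S,S)-bis(1-phenylethyl)amine, n-BuLi, LiCl, THF, −78 °C; 8, −100 → −78 °C; then N-(5-chloropyridin-2-yl)bis(trifluoromethanesulfonimide), −78 → −20 °C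
Reagents that add atoms: N-(5-chloropyridin-2-yl)bis(trifluoromethanesulfonimide), O=S(=O)(N(c1ccc(Cl)cn1)S(=O)(=O)C(F)(F)F)C(F)(F)F
Why: Enantiotopos-selective deprotonation of a 4,4-disubstituted cyclohexanone by a C2-symmetric chiral lithium amide followed by O-sulfonylation of the enolate: ring B rests in the chair with the bulky C11 equatorial and the acyl carbon C7 axial, the amide tells the two axial α-hydrogens at C2 and C4 apart, and removal of the one at C2 makes C6 a stereocentre of the required sense (6S here by the priority rules), while the vinylogous ester offers only a slower, neopentylic γ-CH2.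

Step 6
Reactants: 10 alkenyl triflate
Product: 12 (6S)-7,11,11-trimethyl-9-oxospiro[5.5]undeca-2,7-dien-3-yl trifluoromethanesulfonate, via tertiary allylic alcohol 11 (not isolated)
Conditions: MeLi, CeCl3 (pre-stirred), THF, −78 → −20 °C; then 1 M HCl, 0 °C → rt
Reagents that add atoms: methyllithium, [Li]C; water, O
Why: 1,2-Addition of the weakly basic organocerium reagent to the hindered C7 carbonyl followed by acid-induced Stork–Danheiser transposition (ionisation of the tertiary allylic alcohol, capture of water at C9, loss of isobutanol) gives the enone, the alkenyl triflate tolerating both stages and the passing C7 stereocentre being erased.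

Step 7
Reactants: 12 enone; 2 chlorotrimethylsilane
Product: 14 (6R,10R)-10-bromo-7,11,11-trimethyl-9-oxospiro[5.5]undeca-2,7-dien-3-yl trifluoromethanesulfonate (same geometry at C6, descriptor changed by priorities), via silyl dienol ether 13 (not isolated)
Conditions: LiN(i-Pr)2, THF, −78 °C; 2; then NBS, −78 → 0 °C
Reagents that add atoms: N-bromosuccinimide, O=C1CCC(=O)N1Br; chlorotrimethylsilane (2), C[Si](C)(C)Cl (silicon only in 13)
Why: Kinetic α′-deprotonation of the cyclohexenone at C10 (C6 carries no hydrogen), O-silylation to the cross-conjugated 2-silyloxydiene and electrophilic bromination at its nucleophilic terminus C10 place the bromine regiospecifically, the electron-poor alkenyl triflate staying untouched; C10 is formed without reliable control but stays epimerisable next to the ketone and is corrected in step 8.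

Step 8
Reactants: 14 α′-bromoenone
Product: 15 (6R,10R)-9-acetoxy-10-bromo-11,11-dimethyl-7-methylidenespiro[5.5]undeca-2,8-dien-3-yl trifluoromethanesulfonate
Conditions: isopropenyl acetate, TsOH·H2O (cat.), reflux, slow removal of acetone
Reagents that add atoms: isopropenyl acetate, CC(=C)OC(C)=O
Why: Acid-catalysed thermodynamic enol acetylation of an enone gives the linearly conjugated dienol acetate, here by loss of a C14 hydrogen because C6 is quaternary, and since the C10 epimers of 14 interconvert through the C9–C10 enol under the same acid, the material should funnel (Curtin–Hammett situation) into the (10R) diastereomer, in which bromine is pseudo-equatorial and cis to C1 and the C14 methylene leans over the flat C1–C2=C3 arm instead of over the C5–C4 arm with its axial hydrogen.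

Step 9
Reactants: 15 dienol acetate
Product: 17 (6R,9S,10R)-10-bromo-9-hydroxy-11,11-dimethyl-7-methylidenespiro[5.5]undec-2-en-3-yl trifluoromethanesulfonate, via methylene bromoketone 16 (not isolated)
Conditions: NaBH4, EtOH–THF, −10 → 0 °C
Reagents that add atoms: none
Why: Deconjugative borohydride reduction of a dienol acetate, the classical way from a steroidal enone to the β,γ-unsaturated alcohol: ethanolysis frees the dienolate, kinetic protonation at the α-carbon C8 gives the β,γ-unsaturated ketone 16, and this is reduced faster than it reconjugates, hydride coming in along the equatorial trajectory because the axial C11 methyl blocks the other face, so that the hydroxyl ends up axial and cis to the equatorial bromine (9S).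

Step 10
Reactants: 17 cis-bromohydrin
Product: 18 (6R,9S,10R)-9-acetoxy-10-bromo-11,11-dimethyl-7-methylidenespiro[5.5]undec-2-en-3-yl trifluoromethanesulfonate
Conditions: Ac2O, pyridine, DMAP (cat.), CH2Cl2, rt
Reagents that add atoms: acetic anhydride, CC(=O)OC(C)=O
Why: DMAP-catalysed acylation of the hindered axial secondary alcohol proceeds with retention at C9, and a cis-bromohydrin cannot close to an epoxide under the mildly basic conditions.

Step 11
Reactants: 18 acetoxy triflate
Product: 19 (6R,9S,10R)-10-bromo-3,11,11-trimethyl-7-methylidenespiro[5.5]undec-2-en-9-yl acetate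
Conditions: MeZnCl, Pd(PPh3)4 (5 mol %), THF, rt → 45 °C
Reagents that add atoms: methylzinc chloride, C[Zn]Cl
Why: Negishi cross-coupling, in which zerovalent palladium inserts into the alkenyl C3–O bond far faster than into the hindered secondary C10–Br bond and the methyl group is passed on from zinc, fixes the trisubstituted alkene at C2=C3 so that C6 keeps its configuration, while the non-allylic acetate and the organozinc reagent ignore each other.

Step 12
Reactants: 19 diene acetate
Product: 20 (2R,3S,6R,9S,10R)-10-bromo-2,3-epoxy-3,11,11-trimethyl-7-methylidenespiro[5.5]undecan-9-yl acetate (oxygen cis to C11)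
Conditions: 1,2:4,5-di-O-isopropylidene-β-D-erythro-hexo-2,3-diulo-2,6-pyranose (30 mol %), Oxone (2KHSO5·KHSO4·K2SO4), K2CO3, Bu4NHSO4, MeCN–dimethoxymethane / aq. Na2B4O7–Na2EDTA, 0 °C
Reagents that add atoms: potassium peroxymonosulfate, [K+].[O-]S(=O)(=O)OO
Why: Shi epoxidation, in which the chiral dioxirane prefers the electron-rich trisubstituted C2=C3 bond to the hindered 1,1-disubstituted C7=C14 bond and the spiro transition state of the D-fructose-derived catalyst delivers oxygen to the face cis to C11, which is also the face left open by the axial C7 and its methylene group, sets (2R,3S).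

Step 13
Reactants: 20 epoxide
Product: 21 (2S,3S,6R,9S,10R)-10-bromo-2-chloro-3-hydroxy-3,11,11-trimethyl-7-methylidenespiro[5.5]undecan-9-yl acetate
Conditions: LiCl, AcOH, THF, rt → 45 °C
Reagents that add atoms: lithium chloride, [Li+].[Cl-]
Why: Weakly acidic halide opening of a trisubstituted epoxide (SN2), with chloride attacking the secondary C2 from the face opposite to the C–O bond, which is also the trans-diaxial (Fürst–Plattner) mode of the half-chair with C11 equatorial, inverts C2 to (2S) and leaves the oxygen on C3 as the tertiary alcohol anti to chlorine.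

Step 14
Reactants: 21 chlorohydrin
Product: 22 9-acetylisoobtusol, (2S,3S,6R,9S,10R)-3,10-dibromo-2-chloro-3,11,11-trimethyl-7-methylidenespiro[5.5]undecan-9-yl acetate
Conditions: 1-bromo-N,N,2-trimethylprop-1-en-1-amine, CH2Cl2, −20 °C → rt
Reagents that add atoms: 1-bromo-N,N,2-trimethylprop-1-en-1-amine, CC(C)=C(Br)N(C)C
Why: Neutral deoxybromination of a tertiary alcohol with an α-bromoenamine, in which the alcohol adds to the derived keteniminium ion, the alkoxyiminium group leaves the tertiary C3 with anchimeric help from the antiperiplanar C2 chlorine and bromide opens the unsymmetrical chloronium ion at its tertiary carbon anti to chlorine, amounts to retention and gives (3S) trans to chlorine, while the absence of free HBr spares C7=C14.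

**Compound list**
1 | ethyl 1,4-dioxaspiro[4.5]decane-8-carboxylate | CCOC(=O)C1CCC2(CC1)OCCO2 | starting material
2 | chlorotrimethylsilane | C[Si](C)(C)Cl | starting material
3 | [ethoxy(1,4-dioxaspiro[4.5]decan-8-ylidene)methoxy]trimethylsilane | CCOC(O[Si](C)(C)C)=C1CCC2(CC1)OCCO2 | intermediate
4 | mesityl oxide | CC(C)=CC(C)=O | starting material
5 | ethyl 8-[2-methyl-4-(trimethylsilyloxy)pent-3-en-2-yl]-1,4-dioxaspiro[4.5]decane-8-carboxylate | CCOC(=O)C1(CCC2(CC1)OCCO2)C(C)(C)C=C(C)O[Si](C)(C)C | intermediate (not isolated)
6 | 11,11-dimethylspiro[5.5]undecane-3,7,9-trione 3-ethylene ketal | O=C1CC(=O)CC(C)(C)C12CCC3(CC2)OCCO3 | intermediate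
7 | 11,11-dimethylspiro[5.5]undecane-3,7,9-trione | O=C1CC(=O)CC(C)(C)C12CCC(=O)CC2 | intermediate
8 | 11,11-dimethyl-9-(2-methylpropoxy)spiro[5.5]undec-8-ene-3,7-dione | O=C1C=C(OCC(C)C)CC(C)(C)C12CCC(=O)CC2 | intermediate
9 | lithium (6S)-C2=C3 enolate of 8 | O=C1C=C(OCC(C)C)CC(C)(C)[C@@]12CCC(O[Li])=CC2 | intermediate (not isolated)
10 | (6S)-11,11-dimethyl-9-(2-methylpropoxy)-7-oxospiro[5.5]undeca-2,8-dien-3-yl trifluoromethanesulfonate | O=C1C=C(OCC(C)C)CC(C)(C)[C@@]12CCC(OS(=O)(=O)C(F)(F)F)=CC2 | intermediate
11 | (6S)-7-hydroxy-7,11,11-trimethyl-9-(2-methylpropoxy)spiro[5.5]undeca-2,8-dien-3-yl trifluoromethanesulfonate (either C7 epimer) | CC1(O)C=C(OCC(C)C)CC(C)(C)[C@@]12CCC(OS(=O)(=O)C(F)(F)F)=CC2 | intermediate (not isolated)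
12 | (6S)-7,11,11-trimethyl-9-oxospiro[5.5]undeca-2,7-dien-3-yl trifluoromethanesulfonate | CC1=CC(=O)CC(C)(C)[C@@]12CCC(OS(=O)(=O)C(F)(F)F)=CC2 | intermediate
13 | (6R)-7,11,11-trimethyl-9-(trimethylsilyloxy)spiro[5.5]undeca-2,7,9-trien-3-yl trifluoromethanesulfonate | CC1=CC(O[Si](C)(C)C)=CC(C)(C)[C@@]12CCC(OS(=O)(=O)C(F)(F)F)=CC2 | intermediate (not isolated)
14 | (6R,10R)-10-bromo-7,11,11-trimethyl-9-oxospiro[5.5]undeca-2,7-dien-3-yl trifluoromethanesulfonate (C10 still epimerisable) | CC1=CC(=O)[C@H](Br)C(C)(C)[C@@]12CCC(OS(=O)(=O)C(F)(F)F)=CC2 | intermediate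
15 | (6R,10R)-9-acetoxy-10-bromo-11,11-dimethyl-7-methylidenespiro[5.5]undeca-2,8-dien-3-yl trifluoromethanesulfonate | C=C1C=C(OC(C)=O)[C@H](Br)C(C)(C)[C@@]12CCC(OS(=O)(=O)C(F)(F)F)=CC2 | intermediate
16 | (6R,10R)-10-bromo-11,11-dimethyl-7-methylidene-9-oxospiro[5.5]undec-2-en-3-yl trifluoromethanesulfonate | C=C1CC(=O)[C@H](Br)C(C)(C)[C@@]12CCC(OS(=O)(=O)C(F)(F)F)=CC2 | intermediate (not isolated)
17 | (6R,9S,10R)-10-bromo-9-hydroxy-11,11-dimethyl-7-methylidenespiro[5.5]undec-2-en-3-yl trifluoromethanesulfonate | C=C1C[C@H](O)[C@H](Br)C(C)(C)[C@@]12CCC(OS(=O)(=O)C(F)(F)F)=CC2 | intermediate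
18 | (6R,9S,10R)-9-acetoxy-10-bromo-11,11-dimethyl-7-methylidenespiro[5.5]undec-2-en-3-yl trifluoromethanesulfonate | C=C1C[C@H](OC(C)=O)[C@H](Br)C(C)(C)[C@@]12CCC(OS(=O)(=O)C(F)(F)F)=CC2 | intermediate
19 | (6R,9S,10R)-10-bromo-3,11,11-trimethyl-7-methylidenespiro[5.5]undec-2-en-9-yl acetate | C=C1C[C@H](OC(C)=O)[C@H](Br)C(C)(C)[C@@]12CCC(C)=CC2 | intermediate
20 | (2R,3S,6R,9S,10R)-10-bromo-2,3-epoxy-3,11,11-trimethyl-7-methylidenespiro[5.5]undecan-9-yl acetate | C=C1C[C@H](OC(C)=O)[C@H](Br)C(C)(C)[C@@]12CC[C@]3(C)O[C@@H]3C2 | intermediate
21 | (2S,3S,6R,9S,10R)-10-bromo-2-chloro-3-hydroxy-3,11,11-trimethyl-7-methylidenespiro[5.5]undecan-9-yl acetate | C=C1C[C@H](OC(C)=O)[C@H](Br)C(C)(C)[C@@]12CC[C@](C)(O)[C@@H](Cl)C2 | intermediate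
22 | 9-acetylisoobtusol | C=C1C[C@H](OC(C)=O)[C@H](Br)C(C)(C)[C@@]12CC[C@](C)(Br)[C@@H](Cl)C2 | target

**Total step count:** 14. **Longest linear sequence:** 14 steps (from 1).

**Steps most likely to fail**

Step 2. Bond formation between two fully substituted carbons may be too slow even under pressure. The ketene acetal may simply lose silicon. Alkoxide may also trigger retro-Michael fragmentation before the hindered ester is acylated. The fallback sets out from 1 and 4 and returns at 6, and it makes C6–C11 intramolecularly by an Ireland–Claisen rearrangement. Luche reduction of 4 (NaBH4, CeCl3·7H2O, MeOH) gives 4-methylpent-3-en-2-ol F1. Ti(OiPr)4-catalysed transesterification of 1 with it gives 4-methylpent-3-en-2-yl 1,4-dioxaspiro[4.5]decane-8-carboxylate F2. LiN(i-Pr)2 and Me3SiCl followed by warming let the tethered silyl ketene acetal rearrange through a six-membered chair to 8-[(E)-2-methylpent-3-en-2-yl]-1,4-dioxaspiro[4.5]decane-8-carboxylic acid F3. MeI and K2CO3 give methyl 8-[(E)-2-methylpent-3-en-2-yl]-1,4-dioxaspiro[4.5]decane-8-carboxylate F4. Wacker oxidation (PdCl2, CuCl, O2, aqueous DMF), with oxygen entering at C9 away from the neopentylic C10, gives methyl 8-(2-methyl-4-oxopentan-2-yl)-1,4-dioxaspiro[4.5]decane-8-carboxylate F5. KOtBu in THF then closes C7–C8 to 6.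

Step 13. Chloride has to reach C2 past the axial C7 substituent and its methylene group, so the opening may be sluggish. It could then be overtaken by ionisation at the tertiary C3, with chloride or acetate entering there, or by rearrangement of the epoxide. The fallback sets out from 19 and returns at 21, and it replaces the epoxide by a far more reactive cyclic sulfate. OsO4 (cat.) with N-methylmorpholine N-oxide dihydroxylates C2=C3 on the face cis to C11 to give (2R,3S,6R,9S,10R)-10-bromo-2,3-dihydroxy-3,11,11-trimethyl-7-methylidenespiro[5.5]undecan-9-yl acetate F6. SO2Cl2 and Et3N at −78 °C give the 2,3-cyclic sulfate F7. LiCl in DMF opens it at the secondary C2 with inversion to the lithium C3-sulfate monoester of the chlorohydrin F8. Catalytic H2SO4 in wet THF hydrolyses this to 21.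

Step 14. The tertiary cation may lose a proton instead of taking up bromide. Stereochemistry may leak if chlorine fails to bridge. Any acid liberated by elimination may add to C7=C14. The fallback sets out from 21 and returns at 22, and it separates activation from substitution. Trifluoroacetic anhydride and pyridine convert 21 into the C3 trifluoroacetate of chlorohydrin 21 F9. This discrete ester is then ionised at low temperature with MgBr2·OEt2 in CH2Cl2. The Lewis acid pulls on the carboxylate while delivering bromide within the ion pair, anti to chlorine.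

**Further compounds**
F1 | step 2 | 4-methylpent-3-en-2-ol (racemic) | CC(O)C=C(C)C
F2 | step 2 | 4-methylpent-3-en-2-yl 1,4-dioxaspiro[4.5]decane-8-carboxylate | CC(OC(=O)C1CCC2(CC1)OCCO2)C=C(C)C
F3 | step 2 | 8-[(E)-2-methylpent-3-en-2-yl]-1,4-dioxaspiro[4.5]decane-8-carboxylic acid | C/C=C/C(C)(C)C1(CCC2(CC1)OCCO2)C(=O)O
F4 | step 2 | methyl 8-[(E)-2-methylpent-3-en-2-yl]-1,4-dioxaspiro[4.5]decane-8-carboxylate | C/C=C/C(C)(C)C1(CCC2(CC1)OCCO2)C(=O)OC
F5 | step 2 | methyl 8-(2-methyl-4-oxopentan-2-yl)-1,4-dioxaspiro[4.5]decane-8-carboxylate | CC(=O)CC(C)(C)C1(CCC2(CC1)OCCO2)C(=O)OC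
F6 | step 13 | (2R,3S,6R,9S,10R)-10-bromo-2,3-dihydroxy-3,11,11-trimethyl-7-methylidenespiro[5.5]undecan-9-yl acetate | C=C1C[C@H](OC(C)=O)[C@H](Br)C(C)(C)[C@@]12CC[C@](C)(O)[C@H](O)C2
F7 | step 13 | 2,3-cyclic sulfate of F6 | C=C1C[C@H](OC(C)=O)[C@H](Br)C(C)(C)[C@@]12CC[C@]3(C)OS(=O)(=O)O[C@@H]3C2
F8 | step 13 | lithium C3-sulfate monoester of chlorohydrin 21 | C=C1C[C@H](OC(C)=O)[C@H](Br)C(C)(C)[C@@]12CC[C@](C)(OS(=O)(=O)[O-])[C@@H](Cl)C2.[Li+]
F9 | step 14 | C3 trifluoroacetate of chlorohydrin 21 | C=C1C[C@H](OC(C)=O)[C@H](Br)C(C)(C)[C@@]12CC[C@](C)(OC(=O)C(F)(F)F)[C@@H](Cl)C2
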